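## Structural features

Carbons are labelled C1–C20 along the target SMILES. C1 and C3 are the geminal methyls on C2; the bromocyclohexane ring is C2–C4–C5–C18–C19–C20; C6 is the exocyclic alkene CH; the cyclopentane is C7–C8–C9–C10–C17; the cyclohexane is C10–C12–C13–C14–C15–C17; C11 and C16 are the methyls on C10 and C15.

The target is a trans-fused hydrindane whose C7 carries, through the E-configured trisubstituted C5=C6 bond, a 4-bromo-3,3-dimethylcyclohexylidene ring. C7, C17 and C15 are contiguous stereocentres, and C17–C10–C12 continue the array: the axial C11 methyl on quaternary C10 is syn-axial to the C15 hydroxyl and flanked by the equatorial C12 bromide, and the C6 substituent on C7 is trans to C15. C20 is cut off from every other stereocentre by the alkene, so only a reagent can set it, and the alkene geometry is defined only by the difference between C4 (next to C2) and C18. The fragile groups are the two secondary bromides next to quaternary carbons (slow substitution, methyl shifts on ionisation), the tertiary C15 alcohol (dehydration, and retro-aldol whenever C6 is a carbonyl) and the trisubstituted alkene (acid moves it into the ring). The real difficulty lies in making both neopentyl C–Br bonds with control, in the trans fusion of a hydrindane, and in the E alkene. The key step uses two features: C12 and C15 bear heteroatoms on either side of the C10(CH3)–C17(H) bond, as the carbonyls do at the methylated double bond of a p-benzoquinone, and the ring C7–C8–C9–C10–C17 can be read as a cyclohexene made from a diene (C6–C7–C8–C9) from which C6 has been pushed out onto C7.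

## Logic of the disconnections

33 from 32: only the O–Si bond on C15 is cut. The tertiary alcohol stays masked through all base, phosphonium and hydride chemistry; the forward step must avoid acid because of the alkene.

32 from 31 from 30: the C20–Br bond is traced to C20–O and then to a C20 ketone. C20 is remote, so it has to be set by a reagent; a ketone between quaternary C2 and a methylene is an ideal case for a catalytic asymmetric reduction. The demand is a substitution with inversion at a carbinol next to a gem-dimethyl carbon.

30 from 29 from 28 from 26 and 27: the cyclohexanone ring is opened at C19–C20 (Dieckmann) and at C2–C4 (enolate alkylation). The ring is built after the alkene, so its geometry never depends on olefinating a nearly symmetric ketone, and no ketone ever sits γ to a bromide. The gain is an allylic bromide plus a four-carbon ester. The demand is SN2 (not SN2′) alkylation with retention of geometry, and ring closure onto a hindered ester.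

26 from 25 from 24 from 19 and 22: the C5=C6 bond is cut by a Horner–Wadsworth–Emmons reaction in which the ester carbon of 22 becomes C4. Its E preference is exactly the required relationship (C4 trans to C7). 22 comes from 20 and 21 by forming C5–C18.

19 from 16 from 14: the C7–C17 bond is cut and C6 is put back between them (Wolff contraction in reverse). This turns a trans-hydrindane into a trans-decalin and gives C7 its exocyclic carbon for free. The demand is a diazo group on C7 only (methylene against methine at C17), migration with retention, and a C7 that can be equilibrated.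

14 from 12 from 11 from 10 from 9: the C12–Br bond is traced to a bromoalkene, an enol triflate and the C12 ketone. Adding hydrogen to C12 from the α face avoids any substitution at a carbon whose backside is eclipsed by C11. The demand is hydrogenation without C–Br hydrogenolysis and without a free hydroxyl that could steer the metal.

9 from 7: the C15–C16 bond is cut (methyl addition). The demand is attack at C15 and not C12, from the equatorial side.

7 from 6 from 5: the C13–O bond and the C13=C14 unsaturation are restored, and C17 is returned to the cis configuration that a cycloaddition gives.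

5 from 2 and 4: C9–C10 and C6–C17 are cut by a Diels–Alder reaction. It makes quaternary C10, the 1,4-dioxygenation and the six carbons of the later cyclopentane in one step. The demand is reaction at the methylated double bond, the CH2 terminus of the diene on C10, and one enantioface. In 2 the methoxy group is on C13: a boron Lewis acid binds the vinylogous-ester carbonyl, which is then C15, so C10 is its β-carbon. In the 2-methoxy-5-methyl isomer the bound carbonyl would be C12 and the orientation would reverse. The diene oxygen is a silyl ether because an acetate β to the C15 carbonyl would be lost by E1cB elimination when C17 is epimerised. 2 comes from 1 by phenol oxidation; 4 comes from 3 by O-silylation.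

## Other disconnections considered

Alternative 1: The cut is the same ring expansion, applied to a different decalin: C7–C8 is broken and C6 re-inserted between C7 and C8, leading to the α-diazo ketone A2 and on to (S)-Wieland–Miescher ketone A1. Forward, irradiation of A2 in methanol would expel nitrogen, shift C8 from C6 to C7 and give the ester A3.
- In favour: A1 is made in quantity by an organocatalytic Robinson annulation, so C10 needs no chiral Lewis acid. The trans fusion would come from a dissolving-metal reduction of the enone, a kinetically controlled step that also delivers the enolate regiodefined at C7. On these two points alternative 1 is the better plan, since the chosen route has to equilibrate C17.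
- Against: A1 has no oxygen at C15, which must be introduced and carried as the silyl ether seen in A3. C12 must travel as a ketal. The C15 methyl must be added after contraction, when the C7 ester shields the α face the nucleophile needs. Without the reductive enolate the C6 ketone has methylenes on both sides, whereas in 14 the choice is methylene against methine.
- Comparison: in mechanism the plans are equal (the same Wolff shift with retention). In structure the chosen plan gets the C12/C15 oxygenation from the quinone. In step count alternative 1 is expected to be equal or slightly longer.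

Alternative 2: The cut is C4–C5 of the bromocyclohexylidene ring. Forward, the alkyne A4 would be hydrozirconated with Cp2Zr(H)Cl and iodinated to the (E)-iodoalkene A5; zinc would insert into the primary C4–I bond and Pd(PPh3)4 would couple the alkylzinc with the iodoalkene to give A6.
- In favour: the geometry follows from a syn addition and is kept in the coupling. On this point alternative 2 is better than the chosen plan, which relies on the E preference of an olefination. The ring closes with both bromides and all stereocentres in place, so the end is short.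
- Against: the open chain must already hold the C20 bromide next to quaternary C2 as one enantiomer, the same substitution problem as step 20 but without a ring to offer a good conformation. The C4 organozinc has the C20 bromide in a 1,3 relationship and can collapse to a gem-dimethylcyclopropane. Zinc must tell a neopentyl iodide from an iodoalkene and two secondary bromides. Zirconium must go to C5 of an alkyne flanked by a methine and a methylene.
- Comparison: in logic the plans are equal (ring closure after the alkene is fixed). In steps alternative 2 is shorter after the hydrindane but pays for it in the chain.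

Alternative 3: The cut is C10–C12 and C15–C17, the six-membered ring itself. Forward, a cationic oxazaborolidine would activate the (E)-enal A7 and its C10=C17 bond would add to the diene A8 to give A9.
- In favour: the E geometry of A7 becomes the trans relationship of C11 and H17 directly, so no epimerisation is needed; on this point alternative 3 is better. α-Methyl enals are the classical substrates of this catalyst. C10 and the C12/C15 oxygens arrive in one step, as in the chosen plan (equal).
- Against: a β-substituted α-methyl enal is a sluggish dienophile and A8 an electron-poor diene. The two acetates of A9 are the same group and must be told apart. The C12 acetate would have to be replaced by bromide by substitution next to C10, which the chosen route avoids. The cyclopentane still has to be built (C8–C9) and C7 functionalised and set, whereas the Wolff contraction delivers the ring with C6 attached.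
- Comparison: alternative 3 is expected to be longer.

Key step: step 3

Assumption: the (R)-oxazaborolidinium is taken to expose the face of C10=C17 that gives (10S); if the binding model assigns the opposite sense, the (S)-catalyst is used and nothing else changes.
Abbreviation: Ind = (1S,3aS,4S,7R,7aS)-4-bromo-3a,7-dimethyl-7-(triethylsilyloxy)octahydro-1H-inden-1-yl (C7 is its C1; 1R in F9 and F10).

## Steps

Step 1
Reactants: 1 2-methoxy-6-methylphenol
Product: 2 2-methoxy-6-methyl-1,4-benzoquinone
Conditions: O2 (1 atm), Co(salen) (5 mol %), DMF, rt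
Reagents that add atoms: dioxygen, O=O
Why: Aerobic cobalt-salen oxidation of a 2,6-disubstituted phenol with a free para position gives the p-quinone (phenol-to-quinone oxidation); no stereocentre is formed.

Step 2
Reactants: 3 (E)-but-2-enal
Product: 4 (E)-1-(triethylsilyloxy)buta-1,3-diene
Conditions: Et3SiOTf, Et3N, Et2O, 0 °C to rt
Reagents that add atoms: triethylsilyl trifluoromethanesulfonate, CC[Si](CC)(CC)OS(=O)(=O)C(F)(F)F
Why: O-Silylation of the enal and γ-deprotonation (silyl dienol ether formation) should give mainly the (E)-diene; any (Z)-isomer reaches the s-cis form poorly and stays out of the cycloaddition.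

Step 3
Reactants: 2 2-methoxy-6-methyl-1,4-benzoquinone; 4 (E)-1-(triethylsilyloxy)buta-1,3-diene
Product: 5 (4aS,5R,8aS)-2-methoxy-8a-methyl-5-(triethylsilyloxy)-4a,5,8,8a-tetrahydronaphthalene-1,4-dione (cis-fused adduct)
Conditions: (R)-B-(o-tolyl)-α,α-diphenylprolinol oxazaborolidine (20 mol %), Tf2NH (18 mol %), CH2Cl2, −78 °C; Et3N quench
Reagents that add atoms: none
Why: The oxazaborolidine protonated by Tf2NH is a cationic boron Lewis acid that binds the more basic carbonyl of 2, the vinylogous-ester carbonyl C15, at the lone pair syn to C17–H, and the activated C10=C17 bond undergoes a concerted, asynchronous endo [4+2] cycloaddition with the s-cis diene (closest known reaction type: cationic oxazaborolidine-catalysed enantioselective Diels–Alder reactions of 2,6-disubstituted benzoquinones with silyloxy dienes). The ring closed is the cyclohexene C6–C7–C8–C9–C10–C17, by suprafacial [4+2] union of the four diene carbons with C10 and C17 (bonds C9–C10 and C6–C17). C10 is set by the catalyst: the diene should add to the face of C10=C17 not covered by the aryl group of the catalyst, giving (10S) under the stated assumption. C17 follows from suprafacial addition (H cis to C11, corrected in step 4) and C6 from the endo rule (silyloxy cis to C15, removed later by oxidation). Site selectivity is needed and comes from the methoxy group, which makes C13=C14 an enol ether that does not act as a dienophile. Regioselectivity is needed and comes from placing the methoxy group on C13: the Lewis-acid-bound carbonyl is then C15, C10 is its β-carbon and takes the nucleophilic CH2 terminus (C9), while the oxygenated terminus C6 bonds to C17. Enantioface selectivity is needed and rests on two-point binding (B–O and C17–H···O) of the quinone to the catalyst.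

Step 4
Reactants: 5 cis-fused adduct
Product: 6 (4aR,5R,8aS)-2-methoxy-8a-methyl-5-(triethylsilyloxy)-4a,5,8,8a-tetrahydronaphthalene-1,4-dione (trans-fused)
Conditions: KOtBu (0.1 equiv), tBuOH–THF, 0 °C; AcOH
Reagents that add atoms: none
Why: Base-mediated enolisation–reprotonation at C17 (the only α-hydrogen of C15) should move the adduct to the trans-fused ene-dione, as in the parent methyl-substituted quinone adducts; a silanolate is a poorer leaving group than acetate, which holds back E1cB loss of the C6 oxygen, and unchanged 5 is recycled.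

Step 5
Reactants: 6 trans-fused adduct
Product: 7 (4aS,8R,8aR)-4a-methyl-8-(triethylsilyloxy)-2,3,4a,5,8,8a-hexahydronaphthalene-1,4-dione
Conditions: SmI2 (4.5 equiv), THF–MeOH, −78 °C; pH 7 buffer
Reagents that add atoms: none
Why: Divalent samarium reduces the ene-dione to the saturated dione and then cleaves the C13–OMe bond α to the C12 carbonyl (reductive cleavage of an α-alkoxy ketone); the cold buffered quench is meant to keep C17 from re-equilibrating.

Step 6
Reactants: 7 trans-fused dione
Product: 9 (4R,4aR,5R,8aS)-4,8a-dimethyl-4,5-bis(triethylsilyloxy)-3,4,4a,5,8,8a-hexahydronaphthalen-1(2H)-one, via bromomagnesium alkoxide 8 (not isolated)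
Conditions: MeMgBr (1.3 equiv), THF, −78 to −30 °C; then Et3SiOTf (1.6 equiv), −78 to 0 °C
Reagents that add atoms: methylmagnesium bromide, C[Mg]Br; triethylsilyl trifluoromethanesulfonate, CC[Si](CC)(CC)OS(=O)(=O)C(F)(F)F
Why: Grignard addition goes to C15 in preference to C12, which sits next to quaternary C10; the axial path at C15 is blocked by the syn-axial C11 methyl, so methyl enters equatorially from the α face and the axial β-alkoxide is silylated in the same flask.

Step 7
Reactants: 9 bis(silyl ether) ketone
Product: 10 (4R,4aR,5R,8aS)-4,8a-dimethyl-4,5-bis(triethylsilyloxy)-3,4,4a,5,8,8a-hexahydronaphthalen-1-yl trifluoromethanesulfonate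
Conditions: KN(SiMe3)2 (1.2 equiv), THF, −78 °C; PhNTf2, −78 to 0 °C
Reagents that add atoms: N-phenylbis(trifluoromethanesulfonimide), O=S(=O)(N(c1ccccc1)S(=O)(=O)C(F)(F)F)C(F)(F)F
Why: Enol triflate formation: C12 can enolise only towards C13 because C10 is quaternary, so one potassium enolate forms and is trapped on oxygen.

Step 8
Reactants: 10 enol triflate
Product: 11 (4R,4aR,5R,8aS)-1-bromo-4,8a-dimethyl-4,5-bis(triethylsilyloxy)-3,4,4a,5,8,8a-hexahydronaphthalene
Conditions: Ni(cod)2 (10 mol %), LiBr (3 equiv), DMA–THF, rt
Reagents that add atoms: lithium bromide, [Li+].[Br-]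
Why: Nickel-catalysed triflate-to-bromide exchange of an enol triflate (oxidative addition to zerovalent nickel, halide exchange, reductive elimination) gives the bromoalkene without touching the silyl ethers or the ring alkene.

Step 9
Reactants: 11 bromoalkene
Product: 12 (1S,4R,4aR,5R,8aS)-1-bromo-4,8a-dimethyl-4,5-bis(triethylsilyloxy)decahydronaphthalene
Conditions: H2 (1–10 bar), [Ir(cod)(PCy3)(py)]PF6 (10 mol %), CH2Cl2, rt
Reagents that add atoms: none
Why: Homogeneous hydrogenation with the cationic iridium catalyst saturates C7=C8 and the bromoalkene without C–Br hydrogenolysis; hydrogen reaches C12=C13 from the α face because the β face carries the C11 methyl and the axial silyloxy group on C15 (silylated, so it cannot bind the metal), which leaves the C12 bromide equatorial and β.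

Step 10
Reactants: 12 saturated bromide
Product: 14 (4aS,5S,8R,8aS)-5-bromo-4a,8-dimethyl-8-(triethylsilyloxy)octahydronaphthalen-1(2H)-one, via C6 alcohol 13 (not isolated)
Conditions: PPTS (0.2 equiv), MeOH–CH2Cl2, 0 °C; evaporate; Dess–Martin periodinane, NaHCO3, CH2Cl2, rt
Reagents that add atoms: none
Why: Acid-catalysed methanolysis removes the secondary triethylsilyl ether much faster than the tertiary one wedged between C10 and C17; buffered Dess–Martin oxidation then gives the C6 ketone without epimerising C17.

Step 11
Reactants: 14 C6 ketone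
Product: 16 (4aS,5S,8R,8aS)-5-bromo-2-diazo-4a,8-dimethyl-8-(triethylsilyloxy)octahydronaphthalen-1(2H)-one, via trifluoroacetyl ketone 15 (not isolated)
Conditions: LiN(SiMe3)2 (1.1 equiv), THF, −78 °C; CF3CO2CH2CF3; then MsN3, Et3N, H2O, MeCN, rt
Reagents that add atoms: methanesulfonyl azide, CS(=O)(=O)N=[N+]=[N-]
Why: Detrifluoroacetylative diazo transfer (a Regitz-type diazo transfer): kinetic deprotonation takes the C7 methylene and not the hindered C17 methine, the trifluoroacetyl group activates C7 and leaves with the sulfonamide; the silyl ether on C15 rules out retro-aldol cleavage.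

Step 12
Reactants: 16 α-diazo ketone
Product: 19 methyl (1R,3aS,4S,7R,7aS)-4-bromo-3a,7-dimethyl-7-(triethylsilyloxy)octahydro-1H-indene-1-carboxylate, via ketene 17 (not isolated), via C7-epimeric ester 18 (not isolated)
Conditions: hν (>300 nm, Pyrex), MeOH, rt; then NaOMe (0.3 equiv), MeOH, rt
Reagents that add atoms: methanol, CO
Why: Photochemical Wolff rearrangement: loss of N2 with 1,2-shift of C17 from C6 to C7 (retention at C17) gives the ketene, which methanol traps; methoxide then equilibrates C7 to the ester trans to the C15 substituent on C17, the configuration of the target.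

Step 13
Reactants: 20 triethyl phosphonoacetate; 21 tert-butyl acrylate
Product: 22 5-tert-butyl 1-ethyl 2-(diethoxyphosphoryl)pentanedioate
Conditions: NaOEt (0.1 equiv), EtOH, 0 °C to rt; 20 in excess
Reagents that add atoms: none
Why: Base-catalysed Michael addition of the phosphonoacetate carbanion to the acrylate; the excess of 20 limits double addition.

Step 14
Reactants: 19 trans ester; 22 phosphonate
Product: 24 5-tert-butyl 1-ethyl (2E)-2-(Ind-methylidene)pentanedioate, via aldehyde 23 (not isolated)
Conditions: iBu2AlH (1.1 equiv), CH2Cl2, −78 °C; then 22/NaH in THF, −78 °C to rt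
Reagents that add atoms: none
Why: Partial reduction to the aluminium hemiacetal and Horner–Wadsworth–Emmons olefination in one flask avoid handling the aldehyde; with an α-substituted phosphonoacetate the olefination is under thermodynamic control and puts the ester (future C4) trans to C7, the E alkene.

Step 15
Reactants: 24 (E)-enoate
Product: 25 tert-butyl (4E)-4-(hydroxymethyl)-5-Ind-pent-4-enoate
Conditions: iBu2AlH (2.5 equiv), CH2Cl2, −78 °C; potassium sodium tartrate work-up
Reagents that add atoms: none
Why: iBu2AlH reduces the conjugated ethyl ester to the allylic alcohol at −78 °C while the bulky tert-butyl ester survives (steric chemoselectivity between esters); the alkene geometry is untouched.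

Step 16
Reactants: 25 allylic alcohol
Product: 26 tert-butyl (4E)-4-(bromomethyl)-5-Ind-pent-4-enoate
Conditions: CBr4, PPh3, CH2Cl2, 0 °C
Reagents that add atoms: carbon tetrabromide, BrC(Br)(Br)Br
Why: Appel reaction at an unhindered primary allylic alcohol: SN2 at C4, no allylic transposition, geometry retained.

Step 17
Reactants: 26 allylic bromide; 27 methyl isobutyrate
Product: 29 tert-butyl (5E)-5-(Ind-methylidene)-3,3-dimethyl-2-oxocyclohexane-1-carboxylate, via diester 28 (not isolated)
Conditions: 27, LiN(iPr)2, THF, −78 °C; add 26, −78 to 0 °C; then KOtBu, 0 °C to rt; NH4Cl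
Reagents that add atoms: none
Why: C-Alkylation of the lithium enolate of 27 by the primary allylic bromide (SN2, not SN2′, since C6 is hindered) creates quaternary C2; tert-butoxide then drives a Dieckmann condensation of the C19 enolate onto the non-enolisable C20 ester, closing the six-membered ring with the alkene geometry already fixed.

Step 18
Reactants: 29 β-keto ester
Product: 30 (4E)-4-(Ind-methylidene)-2,2-dimethylcyclohexan-1-one
Conditions: DMSO–H2O, 130 °C
Reagents that add atoms: none
Why: Thermal loss of isobutene from the tert-butyl β-keto ester and decarboxylation of the β-keto acid under neutral conditions; acid is avoided to protect the exocyclic alkene and the silyl ether.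

Step 19
Reactants: 30 ketone
Product: 31 (1R,4E)-4-(Ind-methylidene)-2,2-dimethylcyclohexan-1-ol
Conditions: (S)-2-methyl-CBS-oxazaborolidine (20 mol %), catecholborane, toluene, −78 to −40 °C
Reagents that add atoms: none
Why: Corey–Bakshi–Shibata reduction: with a quaternary carbon on one side and a methylene on the other, the (S)-catalyst should give the (20R)-alcohol under reagent control, independent of the distant hydrindane; catecholborane does not hydroborate the alkene at this temperature.

Step 20
Reactants: 31 (20R)-alcohol
Product: 32 {[(1S,3aS,4S,7R,7aS)-4-bromo-1-{(E)-[(4S)-4-bromo-3,3-dimethylcyclohexylidene]methyl}-3a,7-dimethyloctahydro-1H-inden-7-yl]oxy}triethylsilane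
Conditions: CBr4, P(n-C8H17)3, toluene, 70 °C
Reagents that add atoms: carbon tetrabromide, BrC(Br)(Br)Br
Why: Appel-type bromination with inversion (alkoxyphosphonium, SN2 by bromide), (20R) to (20S): in the flexible monocyclic ring the leaving group can sit equatorial so that bromide comes in along the axial direction without eclipsing a C2 methyl; the trialkylphosphine variant is the one used for carbinols next to a gem-dimethyl carbon.

Step 21
Reactants: 32 silyl ether
Product: 33 (3S,3aS,4R,7S,7aS)-7-bromo-3-{(E)-[(4S)-4-bromo-3,3-dimethylcyclohexylidene]methyl}-4,7a-dimethyloctahydro-1H-inden-4-ol (CNP0119865.1)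
Conditions: HF·pyridine, pyridine, THF, 0 °C to rt
Reagents that add atoms: none
Why: Buffered fluoride cleavage of the tertiary triethylsilyl ether; nothing acidic enough to move the alkene or ionise C15 is present.

## Compound list

1 | 2-methoxy-6-methylphenol | COc1cccc(C)c1O | starting material
2 | 2-methoxy-6-methyl-1,4-benzoquinone | COC1=CC(=O)C=C(C)C1=O | intermediate
3 | (E)-but-2-enal | C/C=C/C=O | starting material
4 | (E)-1-(triethylsilyloxy)buta-1,3-diene | C=C/C=C/O[Si](CC)(CC)CC | intermediate
5 | (4aS,5R,8aS)-2-methoxy-8a-methyl-5-(triethylsilyloxy)-4a,5,8,8a-tetrahydronaphthalene-1,4-dione | CC[Si](CC)(CC)O[C@@H]1C=CC[C@]2(C)C(=O)C(OC)=CC(=O)[C@H]12 | intermediate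
6 | (4aR,5R,8aS)-2-methoxy-8a-methyl-5-(triethylsilyloxy)-4a,5,8,8a-tetrahydronaphthalene-1,4-dione | CC[Si](CC)(CC)O[C@@H]1C=CC[C@]2(C)C(=O)C(OC)=CC(=O)[C@@H]12 | intermediate
7 | (4aS,8R,8aR)-4a-methyl-8-(triethylsilyloxy)-2,3,4a,5,8,8a-hexahydronaphthalene-1,4-dione | CC[Si](CC)(CC)O[C@@H]1C=CC[C@]2(C)C(=O)CCC(=O)[C@@H]12 | intermediate
8 | bromomagnesium alkoxide of (4R,4aR,5R,8aS)-4-hydroxy-4,8a-dimethyl-5-(triethylsilyloxy)-3,4,4a,5,8,8a-hexahydronaphthalen-1(2H)-one | CC[Si](CC)(CC)O[C@@H]1C=CC[C@]2(C)C(=O)CC[C@@](C)(O[Mg]Br)[C@@H]12 | intermediate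
9 | (4R,4aR,5R,8aS)-4,8a-dimethyl-4,5-bis(triethylsilyloxy)-3,4,4a,5,8,8a-hexahydronaphthalen-1(2H)-one | CC[Si](CC)(CC)O[C@@H]1C=CC[C@]2(C)C(=O)CC[C@@](C)(O[Si](CC)(CC)CC)[C@@H]12 | intermediate
10 | (4R,4aR,5R,8aS)-4,8a-dimethyl-4,5-bis(triethylsilyloxy)-3,4,4a,5,8,8a-hexahydronaphthalen-1-yl trifluoromethanesulfonate | CC[Si](CC)(CC)O[C@@H]1C=CC[C@]2(C)C(OS(=O)(=O)C(F)(F)F)=CC[C@@](C)(O[Si](CC)(CC)CC)[C@@H]12 | intermediate
11 | (4R,4aR,5R,8aS)-1-bromo-4,8a-dimethyl-4,5-bis(triethylsilyloxy)-3,4,4a,5,8,8a-hexahydronaphthalene | CC[Si](CC)(CC)O[C@@H]1C=CC[C@]2(C)C(Br)=CC[C@@](C)(O[Si](CC)(CC)CC)[C@@H]12 | intermediate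
12 | (1S,4R,4aR,5R,8aS)-1-bromo-4,8a-dimethyl-4,5-bis(triethylsilyloxy)decahydronaphthalene | CC[Si](CC)(CC)O[C@@H]1CCC[C@]2(C)[C@@H](Br)CC[C@@](C)(O[Si](CC)(CC)CC)[C@@H]12 | intermediate
13 | (1R,4aS,5S,8R,8aR)-5-bromo-4a,8-dimethyl-8-(triethylsilyloxy)decahydronaphthalen-1-ol | O[C@@H]1CCC[C@]2(C)[C@@H](Br)CC[C@@](C)(O[Si](CC)(CC)CC)[C@@H]12 | intermediate
14 | (4aS,5S,8R,8aS)-5-bromo-4a,8-dimethyl-8-(triethylsilyloxy)octahydronaphthalen-1(2H)-one | O=C1CCC[C@]2(C)[C@@H](Br)CC[C@@](C)(O[Si](CC)(CC)CC)[C@@H]12 | intermediate
15 | 2-(trifluoroacetyl) derivative of 14 (C7 not defined, enolised) | O=C1C(C(=O)C(F)(F)F)CC[C@]2(C)[C@@H](Br)CC[C@@](C)(O[Si](CC)(CC)CC)[C@@H]12 | intermediate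
16 | (4aS,5S,8R,8aS)-5-bromo-2-diazo-4a,8-dimethyl-8-(triethylsilyloxy)octahydronaphthalen-1(2H)-one | O=C1C(=[N+]=[N-])CC[C@]2(C)[C@@H](Br)CC[C@@](C)(O[Si](CC)(CC)CC)[C@@H]12 | intermediate
17 | (3aS,4S,7R,7aS)-4-bromo-3a,7-dimethyl-1-(oxomethylidene)-7-(triethylsilyloxy)octahydro-1H-indene (ketene) | O=C=C1CC[C@]2(C)[C@@H](Br)CC[C@@](C)(O[Si](CC)(CC)CC)[C@@H]12 | intermediate
18 | methyl (1S,3aS,4S,7R,7aS)-4-bromo-3a,7-dimethyl-7-(triethylsilyloxy)octahydro-1H-indene-1-carboxylate (C7 epimer) | COC(=O)[C@H]1CC[C@]2(C)[C@@H](Br)CC[C@@](C)(O[Si](CC)(CC)CC)[C@@H]12 | intermediate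
19 | methyl (1R,3aS,4S,7R,7aS)-4-bromo-3a,7-dimethyl-7-(triethylsilyloxy)octahydro-1H-indene-1-carboxylate | COC(=O)[C@@H]1CC[C@]2(C)[C@@H](Br)CC[C@@](C)(O[Si](CC)(CC)CC)[C@@H]12 | intermediate
20 | triethyl phosphonoacetate | CCOC(=O)CP(=O)(OCC)OCC | starting material
21 | tert-butyl acrylate | C=CC(=O)OC(C)(C)C | starting material
22 | 5-tert-butyl 1-ethyl 2-(diethoxyphosphoryl)pentanedioate | CCOC(=O)C(CCC(=O)OC(C)(C)C)P(=O)(OCC)OCC | intermediate
23 | (1R,3aS,4S,7R,7aS)-4-bromo-3a,7-dimethyl-7-(triethylsilyloxy)octahydro-1H-indene-1-carbaldehyde | O=C[C@@H]1CC[C@]2(C)[C@@H](Br)CC[C@@](C)(O[Si](CC)(CC)CC)[C@@H]12 | intermediate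
24 | 5-tert-butyl 1-ethyl (2E)-2-(Ind-methylidene)pentanedioate | CCOC(=O)/C(CCC(=O)OC(C)(C)C)=C/[C@@H]1CC[C@]2(C)[C@@H](Br)CC[C@@](C)(O[Si](CC)(CC)CC)[C@@H]12 | intermediate
25 | tert-butyl (4E)-4-(hydroxymethyl)-5-Ind-pent-4-enoate | OC/C(CCC(=O)OC(C)(C)C)=C/[C@@H]1CC[C@]2(C)[C@@H](Br)CC[C@@](C)(O[Si](CC)(CC)CC)[C@@H]12 | intermediate
26 | tert-butyl (4E)-4-(bromomethyl)-5-Ind-pent-4-enoate | BrC/C(CCC(=O)OC(C)(C)C)=C/[C@@H]1CC[C@]2(C)[C@@H](Br)CC[C@@](C)(O[Si](CC)(CC)CC)[C@@H]12 | intermediate
27 | methyl isobutyrate | COC(=O)C(C)C | starting material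
28 | 7-tert-butyl 1-methyl (4E)-4-(Ind-methylidene)-2,2-dimethylheptanedioate | COC(=O)C(C)(C)C/C(CCC(=O)OC(C)(C)C)=C/[C@@H]1CC[C@]2(C)[C@@H](Br)CC[C@@](C)(O[Si](CC)(CC)CC)[C@@H]12 | intermediate
29 | tert-butyl (5E)-5-(Ind-methylidene)-3,3-dimethyl-2-oxocyclohexane-1-carboxylate | CC1(C)C/C(=C/[C@@H]2CC[C@]3(C)[C@@H](Br)CC[C@@](C)(O[Si](CC)(CC)CC)[C@@H]23)CC(C(=O)OC(C)(C)C)C1=O | intermediate
30 | (4E)-4-(Ind-methylidene)-2,2-dimethylcyclohexan-1-one | CC1(C)C/C(=C/[C@@H]2CC[C@]3(C)[C@@H](Br)CC[C@@](C)(O[Si](CC)(CC)CC)[C@@H]23)CCC1=O | intermediate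
31 | (1R,4E)-4-(Ind-methylidene)-2,2-dimethylcyclohexan-1-ol | CC1(C)C/C(=C/[C@@H]2CC[C@]3(C)[C@@H](Br)CC[C@@](C)(O[Si](CC)(CC)CC)[C@@H]23)CC[C@H]1O | intermediate
32 | {[(1S,3aS,4S,7R,7aS)-4-bromo-1-{(E)-[(4S)-4-bromo-3,3-dimethylcyclohexylidene]methyl}-3a,7-dimethyloctahydro-1H-inden-7-yl]oxy}triethylsilane | CC1(C)C/C(=C/[C@@H]2CC[C@]3(C)[C@@H](Br)CC[C@@](C)(O[Si](CC)(CC)CC)[C@@H]23)CC[C@@H]1Br | intermediate
33 | (3S,3aS,4R,7S,7aS)-7-bromo-3-{(E)-[(4S)-4-bromo-3,3-dimethylcyclohexylidene]methyl}-4,7a-dimethyloctahydro-1H-inden-4-ol | CC1(C)C/C(=C/[C@@H]2CC[C@]3(C)[C@@H](Br)CC[C@@](C)(O)[C@@H]23)CC[C@@H]1Br | target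

## Step count and least certain steps

Total steps: 21. Longest linear sequence: 19 (steps 1, 3–12, 14–21).

Step 3 (key step). Most likely failure: erosion of regio- and face selectivity if the boron cation binds C15=O at the lone pair syn to C14–H (a complex that does not organise C10=C17), or a slow reaction at the methyl-bearing β-carbon that gives acid time to destroy the silyl dienol ether. Fallback (sets out from 4, returns at 7): the purchasable isomer 2-methoxy-5-methyl-1,4-benzoquinone F1 would be combined with 4 under a chelating chiral Lewis acid, the tetravalent titanium complex from BINOL and TiCl2(OiPr)2 in toluene at −40 °C. Two-point binding through the methoxy oxygen and the neighbouring carbonyl (C15 in F1) again makes C10 the β-carbon, as in the thermal reaction of this quinone, so the same two bonds should form and give the cis adduct (4aS,8R,8aS)-2-methoxy-4a-methyl-8-(triethylsilyloxy)-4a,5,8,8a-tetrahydronaphthalene-1,4-dione F2. Catalytic KOtBu would epimerise C17, now α to the more acidic non-vinylogous carbonyl, to the trans isomer F3, and SmI2 in THF–MeOH would remove the C14 methoxy group and the ring unsaturation to give 7.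

Step 20. Most likely failure: E2 elimination or a methyl shift from the alkoxyphosphonium ion, because backside attack at a carbon next to C2 is slow; bromide–bromide exchange could also erode configuration. Fallback (sets out from 30, returns at 32): reduction with the (R)-CBS catalyst and catecholborane would give the (20S)-alcohol F4; sulfonylation with 2-[2-(2-methoxyethoxy)ethoxy]benzenesulfonyl chloride (Et3N, DMAP) would give the chelating aryl sulfonate F5; TiBr4 in CH2Cl2 at −78 °C should then deliver bromide from the face of the departing sulfonate (titanium-assisted front-side displacement with retention, a known reaction type for hindered secondary sulfonates), giving 32 without any backside attack.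

Step 4. Most likely failure: an equilibrium that does not favour the trans fusion strongly enough, or E1cB loss of the C6 silanolate from the C17 enolate under the alkoxide needed for the weakly acidic vinylogous-ester α′-hydrogen. Fallback (sets out from 5, returns at 7): reduction and epimerisation change places. SmI2 in THF–MeOH would convert 5 into the cis-fused saturated dione (4aS,8R,8aS)-4a-methyl-8-(triethylsilyloxy)-2,3,4a,5,8,8a-hexahydronaphthalene-1,4-dione F6, in which C17–H is α to an ordinary ketone and exchanges under much milder base (K2CO3, MeOH, rt); equilibration of F6 would then give 7.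

Step 9. Most likely failure: hydrogenolysis of the C–Br bond on the metal, or a stalled catalyst that leaves the bromoalkene untouched. Fallback (sets out from 11, returns at 12): a radical hydrogen-atom-transfer hydrogenation (Mn(dpm)3, PhSiH3, tBuOOH, iPrOH, rt) should reduce only the bromoalkene, through a C12 radical that takes its second hydrogen on the axial α face, giving (1S,4R,4aR,5R,8aS)-1-bromo-4,8a-dimethyl-4,5-bis(triethylsilyloxy)-1,2,3,4,4a,5,8,8a-octahydronaphthalene F7; the remaining C7=C8 bond would then be saturated with H2 and RhCl(PPh3)3 to reach 12.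

Step 14. Most likely failure: a sluggish olefination of the hindered aldehyde with the α-substituted phosphonate, with loss of E selectivity under forcing conditions. Fallback (sets out from 19, returns at 28): 19 would be reduced with iBu2AlH and 23 isolated. tert-Butyl 4-bromopent-4-enoate F8 (from tert-butyl acetate, LiN(iPr)2 and 2,3-dibromopropene) would be added to 23 under Nozaki–Hiyama–Kishi conditions (CrCl2, catalytic NiCl2, DMF) to give the allylic alcohol tert-butyl 4-[hydroxy(Ind)methyl]pent-4-enoate F9 as a mixture of C6 epimers. Acylation with isobutyryl chloride (pyridine, DMAP) would give the isobutyrate F10. Ireland–Claisen rearrangement (LiN(iPr)2, Me3SiCl, THF, −78 °C to rt) through a chair with C7 equatorial should give the acid (4E)-7-tert-butoxy-4-(Ind-methylidene)-2,2-dimethyl-7-oxoheptanoic acid F11 with C4 trans to C7 from either epimer. Me3SiCHN2 would convert F11 into 28, which is cyclised with KOtBu as in step 17.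

## Further compounds

F1 | step 3 | 2-methoxy-5-methyl-1,4-benzoquinone | COC1=CC(=O)C(C)=CC1=O
F2 | step 3 | (4aS,8R,8aS)-2-methoxy-4a-methyl-8-(triethylsilyloxy)-4a,5,8,8a-tetrahydronaphthalene-1,4-dione | CC[Si](CC)(CC)O[C@@H]1C=CC[C@]2(C)C(=O)C=C(OC)C(=O)[C@H]12
F3 | step 3 | (4aS,8R,8aR)-2-methoxy-4a-methyl-8-(triethylsilyloxy)-4a,5,8,8a-tetrahydronaphthalene-1,4-dione | CC[Si](CC)(CC)O[C@@H]1C=CC[C@]2(C)C(=O)C=C(OC)C(=O)[C@@H]12
F4 | step 20 | (1S,4E)-4-(Ind-methylidene)-2,2-dimethylcyclohexan-1-ol | CC1(C)C/C(=C/[C@@H]2CC[C@]3(C)[C@@H](Br)CC[C@@](C)(O[Si](CC)(CC)CC)[C@@H]23)CC[C@@H]1O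
F5 | step 20 | (1S,4E)-4-(Ind-methylidene)-2,2-dimethylcyclohexyl 2-[2-(2-methoxyethoxy)ethoxy]benzenesulfonate | CC1(C)C/C(=C/[C@@H]2CC[C@]3(C)[C@@H](Br)CC[C@@](C)(O[Si](CC)(CC)CC)[C@@H]23)CC[C@@H]1OS(=O)(=O)c1ccccc1OCCOCCOC
F6 | step 4 | (4aS,8R,8aS)-4a-methyl-8-(triethylsilyloxy)-2,3,4a,5,8,8a-hexahydronaphthalene-1,4-dione | CC[Si](CC)(CC)O[C@@H]1C=CC[C@]2(C)C(=O)CCC(=O)[C@H]12
F7 | step 9 | (1S,4R,4aR,5R,8aS)-1-bromo-4,8a-dimethyl-4,5-bis(triethylsilyloxy)-1,2,3,4,4a,5,8,8a-octahydronaphthalene | CC[Si](CC)(CC)O[C@@H]1C=CC[C@]2(C)[C@@H](Br)CC[C@@](C)(O[Si](CC)(CC)CC)[C@@H]12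
F8 | step 14 | tert-butyl 4-bromopent-4-enoate | C=C(Br)CCC(=O)OC(C)(C)C
F9 | step 14 | tert-butyl 4-[hydroxy(Ind)methyl]pent-4-enoate (C6 epimers) | C=C(CCC(=O)OC(C)(C)C)C(O)[C@@H]1CC[C@]2(C)[C@@H](Br)CC[C@@](C)(O[Si](CC)(CC)CC)[C@@H]12
F10 | step 14 | tert-butyl 4-[(isobutyryloxy)(Ind)methyl]pent-4-enoate (C6 epimers) | CC(C)C(=O)OC(C(=C)CCC(=O)OC(C)(C)C)[C@@H]1CC[C@]2(C)[C@@H](Br)CC[C@@](C)(O[Si](CC)(CC)CC)[C@@H]12
F11 | step 14 | (4E)-7-tert-butoxy-4-(Ind-methylidene)-2,2-dimethyl-7-oxoheptanoic acid | OC(=O)C(C)(C)C/C(CCC(=O)OC(C)(C)C)=C/[C@@H]1CC[C@]2(C)[C@@H](Br)CC[C@@](C)(O[Si](CC)(CC)CC)[C@@H]12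
A1 | alternative 1 | (S)-Wieland–Miescher ketone | O=C1C=C2CCCC(=O)[C@@]2(C)CC1
A2 | alternative 1 | trans-decalin α-diazo ketone (C12 ketal, C15 silyl ether) | O=C1CC[C@]3(C)C4(OCCO4)CC[C@@H](O[Si](C)(C)C(C)(C)C)[C@H]3C1=[N+]=[N-]
A3 | alternative 1 | trans-hydrindane methyl ester | COC(=O)[C@@H]2CC[C@]3(C)C4(OCCO4)CC[C@@H](O[Si](C)(C)C(C)(C)C)[C@@H]23
A4 | alternative 2 | open-chain alkyne with C4 iodide | ICC(C)(C)[C@@H](Br)CCC#C[C@@H]1CC[C@]2(C)[C@@H](Br)CC[C@@](C)(O[Si](C)(C)C)[C@@H]12
A5 | alternative 2 | (E)-C5 iodoalkene with C4 iodide | ICC(C)(C)[C@@H](Br)CC/C(I)=C\[C@@H]1CC[C@]2(C)[C@@H](Br)CC[C@@](C)(O[Si](C)(C)C)[C@@H]12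
A6 | alternative 2 | C15 trimethylsilyl ether of the target | CC1(C)C/C(=C/[C@@H]2CC[C@]3(C)[C@@H](Br)CC[C@@](C)(O[Si](C)(C)C)[C@@H]23)CC[C@@H]1Br
A7 | alternative 3 | (E)-5-(tert-butyldimethylsilyloxy)-2-methylpent-2-enal | O=C/C(C)=C/CCO[Si](C)(C)C(C)(C)C
A8 | alternative 3 | (1E,3E)-1,4-diacetoxybuta-1,3-diene | CC(=O)O/C=C/C=C/OC(C)=O
A9 | alternative 3 | diacetoxycyclohexene aldehyde | O=C[C@]3(C)[C@H](OC(C)=O)C=C[C@H](OC(C)=O)[C@H]3CCO[Si](C)(C)C(C)(C)C
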